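## Structural features

The target is a germacranolide: a ten-membered carbocycle (C1–C10) fused trans at C6–C7 to an α-methylene-γ-butyrolactone (O6–C12(=O)–C11(=C13)–C7). The carbocycle holds two trisubstituted alkenes, C1=C10 and C4=C5, both cis within the ring, and each carries an acyloxymethyl group: C14 on C10 a methacrylate, C15 on C4 an acetate. Three stereocentres stand side by side, C6 (R), C7 (R) and C8 (R): the lactone oxygen on C6 is trans to the C7 side chain, the free hydroxyl on C8 is cis to it, so O6 and O8 are trans. Fragile groups are the methylene lactone and the methacrylate (Michael acceptors that do not tolerate strong base, hydride or soft nucleophiles), the two allylic esters and the allylic lactone C6–O bond (ionisable), and the 8-hydroxy lactone array (open to translactonisation). The real difficulty is the medium ring with two cis-trisubstituted alkenes of defined geometry, together with the need to tell three oxygens (O8, O14, O15) and two acyl groups apart. The key step exploits that C1 and C6 face each other across the ring and that C10 is next to C1: a C1–C6 bond turns the ring into a decalin in which C4=C5 is a cyclohexene bond (hence cis) and C10(=O) with the C1–C6 oxide is an α,β-epoxy ketone, whose fragmentation returns the ten-membered ring with a C6 ketone and a C1≡C10 alkyne. That alkyne is homopropargylic to O8, so a tether from O8 can put C14 on C10 by syn addition, and the C6 ketone is the handle for C7 and for the lactone.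

## Logic of the disconnections

34 ⇒ 33. Cut: the O14–acyl bond. Reason: the more reactive acrylic ester is attached last. Gain: only one ester is left to place. Demand: acylation must pick the primary O14–H over the hindered secondary O8–H.

33 ⇒ 32. Cut: C11=C13. Reason: the methylene lactone is the most fragile unit and can be made from a C11 phosphonate and a one-carbon aldehyde under carbonate conditions. Gain: in 32 and before it the lactone is saturated at C11 and inert to platinum, palladium and iodonium reagents. Demand: olefination without loss of the C15 acetate.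

32 ⇒ 31. Cut: C10–C14. Reason: a vinyl iodide accepts C14 already at the alcohol oxidation level, so no reduction is needed beside the lactone. Gain: C14 and O14 are removed and the alkene geometry is stored in the C–I bond. Demand: coupling with retention and without ionising the allylic acetate.

31 ⇒ 30 ⇒ 28 (through 29). Cuts: C10–I back to C10–Si, then C10–Si, C1–H and O8–Si. Reason: an Si–H group tethered to O8 reaches C10 through a five-membered ring and adds syn, so the position of C14 and the ring-cis C1=C10 geometry both follow from O8 and from the cycloalkyne. Gain: the alkene becomes the alkyne that the fragmentation delivers. Demand: exo-selective syn hydrosilylation and ipso-iodination with retention.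

28 ⇒ 27 ⇒ 26 ⇒ 25. Cuts: the O8–H is re-silylated, the O15 acetyl C–O bond is cut, the O15 benzylic ether is restored. Reason: O15 must be unmasked first (for the acetate) and O8 second (for the tether), which a silyl ether and an oxidatively cleaved benzyl ether allow. Gain: 25 has every oxygen masked. Demand: each unmasking must leave the other group alone.

25 ⇒ 23 (through 24). Cut: C11–P. Reason: phosphorus is attached through the lactone enolate while no base-sensitive ester is present. Gain: a plain γ-lactone. Demand: phosphorylation on carbon at the only enolisable position.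

23 ⇒ 21 ⇒ 19 (through 22 and 20). Cuts: the lactone C6–O bond (re-formed with inversion), then O6–C12 and C6–H. Reason: hydride should reach C6 of 19 from the face away from the C7 and C8 substituents, which leads to the cis-fused 21; an intramolecular SN2 closure converts it into the trans-fused 23. Gain: C6 is again the ketone that the fragmentation produces. Demand: clean 1,2-reduction and closure with inversion at an allylic carbon.

19 ⇒ 18 ⇒ 17. Cuts: C7–H (epimerisation) and C7–C11. Reason: the two-carbon ester unit should enter trans to the C8 silyloxy group; re-enolisation and protonation from that same face then place it cis to O8. Gain: C7 is a methylene and C8 the only stereocentre. Demand: α′-selective enolisation and two face-selective events controlled by C8.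

17 ⇒ 15 (through 16). Reconnection: C1–C6, the C6 carbonyl oxygen becoming the oxirane oxygen and C1≡C10 becoming C1–C10(=O). Reason: the medium ring and its cis-alkene are then held in two six-membered rings. Gain: ten-membered ring chemistry is replaced by decalin chemistry. Demand: the forward fragmentation must break only C1–C6.

15 ⇒ 14. Cut: the two oxirane C–O bonds. Reason: nucleophilic epoxidation of the enone. Demand: attack on the α,β- and not the γ,δ-bond, without β-elimination of the C8 oxygen.

14 ⇒ 13. Transposition: C10=O and C1=C6 back to C6–OH and C1=C10. Reason: the tertiary bis-allylic alcohol is what ring closure gives, and it is transposed oxidatively without base. Demand: the shift must go to C10.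

13 ⇒ 12. Cut: C4=C5. Reason: metathesis in a six-membered ring gives the cis-trisubstituted alkene from two terminal alkenes, with no stereodefined vinyl halide. Demand: the 1,1-disubstituted alkene must take part.

12 ⇒ 11. Cut: C5–C6. Reason: 1,2-addition of a vinyl nucleophile. Demand: no conjugate addition and no enolisation.

11 ⇒ 9 (through 10). Cut: C1=C10. Reason: an intramolecular phosphonate olefination builds ring A from a chain in which C6 and C10 are at different oxidation levels, so no symmetric 1,3-dione, which would erase C8, is passed. Demand: a base mild enough for two β-silyloxy carbonyl units.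

9 ⇒ 8 + 5. Cut: C1–C6. Reason: acylation of a phosphonate carbanion joins the two building blocks; this is the bond the key step later breaks. Demand: addition to the lactone carbonyl and not enolisation.

8 ⇒ 6 (through 7). Cut: the lactone C–O bond, C10 going back to the acid. Reason: 6 supplies C8 enantiopure with its two carboxyl groups already distinguished. Demand: reduction of the acid beside the ester.

5 ⇒ 3 + 2 (through 4), and 2 ⇒ 1. Cuts: C3–C4 (sp3–sp2 coupling) and the O15 benzyl ether bond. Reason: both halves are simple alkenes. Demand: the vinylic bromide must survive the etherification.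

## Other disconnections considered

Alternative 1: The cut is made at the end, through the C6–O bond of the lactone and the C15–O bond of the acetate.
- Forward step: the diene acid A2 (C15=C4–C5=C6 diene, C12 acid, O8 silyl ether, O14 methacrylate) is treated with Pd(OAc)2, a quinone oxidant and LiOAc in AcOH. Divalent palladium binds the diene, the carboxylate adds to C6 and acetate adds to C15 of the π-allyl intermediate, giving A1; desilylation would finish.
- In its favour: one operation makes the lactone, the C15 acetate and the C4=C5 bond, O15 needs no protecting group, and the methylene lactone appears only at the end. In end-game step economy and in bonds formed by the key step (two C–O bonds against none) it is better than the chosen plan.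
- Against it here: the step does not make the ten-membered ring, so the main problem is moved into the synthesis of A2. The geometry of the new C4=C5 bond depends on the syn or anti form of a π-allyl complex inside a medium ring. The C6 configuration depends on the diene face taken by palladium and on the mode of carboxylate addition. The acrylic acid, the methacrylate and C1=C10 are further sites for divalent palladium.
- Comparison: the two plans are equal in resting on a known reaction class. The chosen plan fixes both alkene geometries by ring constraint, where this one leaves one geometry and one stereocentre to a macrocycle. The total count would not be expected to be lower once A2 has to be made.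

Alternative 2: The cut is the C2–C3 bond.
- Forward step: the open-chain compound A4 (phenylsulfonyl group on C2, primary allylic bromide at C3) is deprotonated at C2 with KN(SiMe3)2, and the sulfonyl-stabilised allyl anion displaces the bromide to close the carbocycle as A3.
- In its favour: the key step forms a skeletal C–C bond and the ring together, so it is more convergent than the chosen key step (better on this point). The C6–C7–C8 triad would be built on an open chain, where stereocontrol is more predictable than on the ring of 17 (better on this point). Closure is remote from the stereocentres, and sulfone closures of medium terpenoid rings are a known class (equal on precedent).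
- Against it: both trisubstituted alkenes must be made with the right geometry in the open chain and keep it. Closure needs high dilution and competes with α/γ ambident reactivity of the anion and with SN2′ attack. The sulfone must then be removed without shifting C1=C10. The tetrahydrofuran must be oxidised at C12 beside other allylic positions, and two primary silyl ethers must be told apart.
- Comparison: the chosen plan is safer for the alkenes and weaker for C6 and C7. After the key step the two are comparable in length, A3 being further from the target in oxidation state.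

Alternative 3: The cut is the C7–C8 bond, reached by ring contraction.
- Forward step: the thirteen-membered cyclic ether A6 (tributylstannyl group on C8, ring oxygen between C8 and C13) undergoes tin–lithium exchange with n-BuLi. The α-alkoxy carbanion shifts [2,3] onto C7, forming C7–C8, freeing O8 and creating C11=C13, to give A5.
- In its favour: a single step forms a skeletal bond, sets C7 and C8, unveils the C8 hydroxyl and the exocyclic methylene and contracts a ring that is easier to close than a ten-membered carbocycle. In bonds and stereocentres made by the key step it is clearly better than the chosen plan, which makes neither. The C8 configuration can be relayed from a configurationally defined stannane.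
- Against it: A6 needs an enantioenriched α-alkoxystannane inside a macrocycle that already holds both trisubstituted alkenes. The [1,2] shift and elimination compete, the C6/C7/C8 relationship depends on a macrocyclic transition state, and the late C12 oxidation and ester differentiation of alternative 2 remain.
- Comparison: it is equal to the chosen plan in that the ring-cis alkenes are inherited and not made by the key step. It is better in what the step builds, and worse in the length and certainty of the way to its precursor.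

Key step: step 10

Remarks on the chemistry (assumptions, each in one line):
- Ring compounds, decalins included, are numbered as germacranolides (ring C1–C10, C14 on C10, C15 on C4, C11–C13 on C7).
- A secondary TBS ether on O8 and a primary trialkylsilyl ether on O15 cannot be cleaved selectively in either order, so O15 is carried as a 4-methoxybenzyl ether.
- A 2-alkylcyclohexane-1,3-dione is enolised and its two carbonyl groups cannot be distinguished by an organometallic addition; C8 is therefore taken from the half-ester 6, assumed to be the commercial (R)-enantiomer used for statin side chains.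
- Alkaline peroxide is expected to enter trans to the C8 silyloxy group, so 15 is drawn with the oxirane on that face; the other epimer would fragment to the same 17.
- Working stereochemical model after the key step: external reagents reach C7 and C6 from the ring face opposite to the C8 silyloxy group, so C7 is set by protonation and C6 by inversion.
- C14 is brought in as CH2OH, because an ester at C14 could not be reduced beside the lactone.

Step 1
Reactants: 1 2-bromoprop-2-en-1-ol
Product: 2 1-{[(2-bromoprop-2-en-1-yl)oxy]methyl}-4-methoxybenzene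
Conditions: NaH, 4-MeOC6H4CH2Cl, n-Bu4NI (cat.), THF, 0 °C → rt
Reagents that add atoms: 4-methoxybenzyl chloride ClCc1ccc(OC)cc1
Why: Williamson ether synthesis; the sodium alkoxide of the primary allylic alcohol displaces the benzylic chloride, and the vinylic C–Br bond is inert to SN2 conditions and is kept for step 2.

Step 2
Reactants: 3 diethyl prop-2-en-1-ylphosphonate; 2 1-{[(2-bromoprop-2-en-1-yl)oxy]methyl}-4-methoxybenzene
Product: 5 diethyl (4-{[(4-methoxybenzyl)oxy]methyl}pent-4-en-1-yl)phosphonate, via alkylborane 4 (not isolated)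
Conditions: 9-BBN-H, THF, 0 °C → rt; then 2, PdCl2(dppf) (3 mol %), K3PO4 (3 M aq.), DMF, 50 °C
Reagents that add atoms: none
Why: Anti-Markovnikov hydroboration of the terminal alkene and B-alkyl Suzuki–Miyaura coupling with the 2-bromoalkene (oxidative addition to zerovalent palladium, phosphate-assisted transmetalation, reductive elimination) join C3 to C4; no stereo element is made.

Step 3
Reactants: 6 (3R)-3-{[tert-butyl(dimethyl)silyl]oxy}-5-methoxy-5-oxopentanoic acid
Product: 8 (4R)-4-{[tert-butyl(dimethyl)silyl]oxy}oxan-2-one, via hydroxy ester 7 (not isolated)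
Conditions: BH3·SMe2, THF, 0 °C → rt; MeOH; then pyridinium 4-toluenesulfonate (cat.), toluene, 60 °C
Reagents that add atoms: none
Why: Borane reduces the free carboxylic acid much faster than the methyl ester, and the δ-hydroxy ester lactonises under mild acid; the silyloxy stereocentre (future C8) is not touched.

Step 4
Reactants: 5 diethyl (4-{[(4-methoxybenzyl)oxy]methyl}pent-4-en-1-yl)phosphonate; 8 (4R)-4-{[tert-butyl(dimethyl)silyl]oxy}oxan-2-one
Product: 9 diethyl [(8R)-8-{[tert-butyl(dimethyl)silyl]oxy}-10-hydroxy-2-{[(4-methoxybenzyl)oxy]methyl}-6-oxodec-1-en-5-yl]phosphonate (both C5 epimers; open form of a hemiketal)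
Conditions: 5 (2.1 equiv), n-BuLi (2.0 equiv), THF, −78 °C; then 8, −78 °C; AcOH
Reagents that add atoms: none
Why: Claisen-type acylation of the α-lithiated phosphonate by the lactone with ring opening forms C1–C6; carbonyl addition at −78 °C should outrun α-deprotonation, so the β-silyloxy group is not eliminated. The second equivalent of carbanion is consumed by the acidic product and the surplus 5 is recovered.

Step 5
Reactants: 9 diethyl [(8R)-8-{[tert-butyl(dimethyl)silyl]oxy}-10-hydroxy-2-{[(4-methoxybenzyl)oxy]methyl}-6-oxodec-1-en-5-yl]phosphonate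
Product: 11 (5R)-5-{[tert-butyl(dimethyl)silyl]oxy}-2-(3-{[(4-methoxybenzyl)oxy]methyl}but-3-en-1-yl)cyclohex-2-en-1-one, via keto aldehyde 10 (not isolated)
Conditions: Dess–Martin periodinane, NaHCO3, CH2Cl2, 0 °C → rt; then LiCl, i-Pr2NEt, MeCN, rt
Reagents that add atoms: none
Why: Dess–Martin oxidation of the primary alcohol, then intramolecular Horner–Wadsworth–Emmons olefination under Masamune–Roush conditions, closes ring A as the six-membered enone (C1=C10); the weak base spares both β-silyloxy carbonyl units.

Step 6
Reactants: 11 (5R)-5-{[tert-butyl(dimethyl)silyl]oxy}-2-(3-{[(4-methoxybenzyl)oxy]methyl}but-3-en-1-yl)cyclohex-2-en-1-one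
Product: 12 (5R)-5-{[tert-butyl(dimethyl)silyl]oxy}-1-ethenyl-2-(3-{[(4-methoxybenzyl)oxy]methyl}but-3-en-1-yl)cyclohex-2-en-1-ol (both C1 epimers)
Conditions: CeCl3 (anhydrous), CH2=CHMgBr, THF, −78 °C
Reagents that add atoms: vinylmagnesium bromide C=C[Mg]Br
Why: Organocerium-mediated 1,2-addition of the vinyl Grignard reagent to the α-substituted enone forms C5–C6 (cerium suppresses enolisation and conjugate addition); the new carbinol centre is erased in step 8, so both epimers are used.

Step 7
Reactants: 12 (5R)-5-{[tert-butyl(dimethyl)silyl]oxy}-1-ethenyl-2-(3-{[(4-methoxybenzyl)oxy]methyl}but-3-en-1-yl)cyclohex-2-en-1-ol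
Product: 13 (3R)-3-{[tert-butyl(dimethyl)silyl]oxy}-6-{[(4-methoxybenzyl)oxy]methyl}-3,4,7,8-tetrahydronaphthalen-4a(2H)-ol (both C4a epimers)
Conditions: RuCl2(=CHPh)(PCy3)(H2IMes) (second-generation Grubbs catalyst, 5 mol %), CH2Cl2 (5 mM), 40 °C
Reagents that add atoms: none
Why: Ring-closing olefin metathesis between the vinyl group and the 1,1-disubstituted alkene, driven by loss of ethene, closes ring B; a six-membered ring allows only the ring-cis C4=C5 geometry, and the trisubstituted C1=C10 alkene does not take part.

Step 8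
Reactants: 13 (3R)-3-{[tert-butyl(dimethyl)silyl]oxy}-6-{[(4-methoxybenzyl)oxy]methyl}-3,4,7,8-tetrahydronaphthalen-4a(2H)-ol
Product: 14 (3S)-3-{[tert-butyl(dimethyl)silyl]oxy}-6-{[(4-methoxybenzyl)oxy]methyl}-3,4,7,8-tetrahydronaphthalen-1(2H)-one
Conditions: [C5H5NH][CrO3Cl] (pyridinium chlorochromate), 4 Å molecular sieves, CH2Cl2, rt
Reagents that add atoms: none
Why: Oxidative 1,3-transposition of a tertiary allylic alcohol by hexavalent chromium (Babler–Dauben oxidation): the chromate ester shifts [3,3] to C10, the only allylic terminus that bears hydrogen, and is oxidised to the conjugated dienone; a shift towards C4 is unproductive and reversible.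

Step 9
Reactants: 14 (3S)-3-{[tert-butyl(dimethyl)silyl]oxy}-6-{[(4-methoxybenzyl)oxy]methyl}-3,4,7,8-tetrahydronaphthalen-1(2H)-one
Product: 15 (3S,4aR,8aS)-3-{[tert-butyl(dimethyl)silyl]oxy}-4a,8a-epoxy-6-{[(4-methoxybenzyl)oxy]methyl}-3,4,4a,7,8,8a-hexahydronaphthalen-1(2H)-one (germacrane numbering: C10 ketone; C1–C6 oxide trans to the C8 silyloxy group; C4=C5)
Conditions: 30% aq. H2O2, NaOH (0.3 equiv), MeOH, 0 °C
Reagents that add atoms: hydrogen peroxide OO
Why: Weitz–Scheffer nucleophilic epoxidation: hydroperoxide adds to the β-carbon C6 and the enolate closes on oxygen, which puts the oxirane on the α,β-bond C1–C6, as in alkaline peroxide epoxidations of linear dienones. Axial attack trans to the C8 silyloxy group should set the face, and substoichiometric hydroxide at 0 °C limits E1cB loss of that group.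

Step 10
Reactants: 15 (3S,4aR,8aS)-3-{[tert-butyl(dimethyl)silyl]oxy}-4a,8a-epoxy-6-{[(4-methoxybenzyl)oxy]methyl}-3,4,4a,7,8,8a-hexahydronaphthalen-1(2H)-one
Product: 17 (2E,9R)-9-{[tert-butyl(dimethyl)silyl]oxy}-3-{[(4-methoxybenzyl)oxy]methyl}cyclodec-2-en-6-yn-1-one (germacrane numbering: C6 ketone; C1≡C10; ring-cis C4=C5), via tosylhydrazone 16 (not isolated)
Conditions: 4-MeC6H4SO2NHNH2 (1.05 equiv), CH2Cl2/AcOH (1:1), −20 °C → rt
Reagents that add atoms: none
Why: The hydrazide condenses with the C10 ketone to give 16, whose ionised N–H opens the oxirane at C1–O to leave oxygen on C6 and a C1=C10 azoalkene. Grob-type fragmentation follows: the C6 oxygen becomes the carbonyl, C1–C6 breaks, C1≡C10 forms and N2 and 4-toluenesulfinate leave. The closest known reaction type is the Eschenmoser–Tanabe fragmentation of bicyclic α,β-epoxy ketone tosylhydrazones to cycloalkynones, such as an octalone oxide going to a cyclodecynone. No ring is closed by bond formation: the ten-membered ring is set free by cleaving the bond shared by the two six-membered rings. No stereocentre is formed; C8 is carried through and the ring-cis C4=C5 geometry is inherited from the cyclohexene. The step needs cleavage of C1–C6 only: in the azoalkene the C10–N and C1–C6 bonds are trans across C1=C10 and antiperiplanar within ring A, and the emerging C6 carbonyl gains conjugation with C4=C5. One equivalent of hydrazide and a low temperature should keep the product enone from condensing and the β-silyloxy ketone from eliminating.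

Step 11
Reactants: 17 (2E,9R)-9-{[tert-butyl(dimethyl)silyl]oxy}-3-{[(4-methoxybenzyl)oxy]methyl}cyclodec-2-en-6-yn-1-one
Product: 18 methyl [(1S,3E,10R)-10-{[tert-butyl(dimethyl)silyl]oxy}-4-{[(4-methoxybenzyl)oxy]methyl}-2-oxocyclodec-3-en-7-yn-1-yl]acetate (C7 epimer; side chain trans to O8)
Conditions: LiN(i-Pr)2, THF, −78 °C; then BrCH2CO2Me, DMPU, −78 → −40 °C
Reagents that add atoms: methyl bromoacetate COC(=O)CBr
Why: Kinetic deprotonation of the enone at the α′ carbon C7 and SN2 alkylation of the lithium enolate form C7–C11. The electrophile should enter the face opposite to the adjacent C8 silyloxy group (1,2-induction as in cyclic β-silyloxy enolates), giving the 7,8-trans epimer that step 12 corrects.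

Step 12
Reactants: 18 methyl [(1S,3E,10R)-10-{[tert-butyl(dimethyl)silyl]oxy}-4-{[(4-methoxybenzyl)oxy]methyl}-2-oxocyclodec-3-en-7-yn-1-yl]acetate
Product: 19 methyl [(1R,3E,10R)-10-{[tert-butyl(dimethyl)silyl]oxy}-4-{[(4-methoxybenzyl)oxy]methyl}-2-oxocyclodec-3-en-7-yn-1-yl]acetate (side chain cis to O8)
Conditions: LiN(SiMe3)2, THF, −78 °C; then 2,6-di-tert-butylphenol, −78 °C
Reagents that add atoms: none
Why: Enolate formation at C7 (the ketone α-hydrogen is more acidic than the ester α-hydrogens) and kinetic protonation by a hindered phenol from the face opposite to the C8 silyloxy group place H7 trans and the acetate arm cis to O8; −78 °C avoids β-elimination from the enolate.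

Step 13
Reactants: 19 methyl [(1R,3E,10R)-10-{[tert-butyl(dimethyl)silyl]oxy}-4-{[(4-methoxybenzyl)oxy]methyl}-2-oxocyclodec-3-en-7-yn-1-yl]acetate
Product: 21 (4E,6S,7S,8R)-8-{[tert-butyl(dimethyl)silyl]oxy}-15-[(4-methoxybenzyl)oxy]-13,14-dinorgermacr-4-en-1(10)-yn-12,6-olide (cis-fused lactone), via hydroxy ester 20 (not isolated)
Conditions: NaBH4, CeCl3·7H2O, MeOH, −78 °C; then pyridinium 4-toluenesulfonate (cat.), CH2Cl2, rt
Reagents that add atoms: none
Why: Luche 1,2-reduction of the cis-enone; hydride should attack C6 from the face opposite to the C7 side chain and the C8 silyloxy group, giving the alcohol cis to the side chain, which closes to the cis-fused γ-lactone with retention at C6.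

Step 14
Reactants: 21 (4E,6S,7S,8R)-8-{[tert-butyl(dimethyl)silyl]oxy}-15-[(4-methoxybenzyl)oxy]-13,14-dinorgermacr-4-en-1(10)-yn-12,6-olide
Product: 23 (4E,6R,7S,8R)-8-{[tert-butyl(dimethyl)silyl]oxy}-15-[(4-methoxybenzyl)oxy]-13,14-dinorgermacr-4-en-1(10)-yn-12,6-olide (trans-fused lactone), via hydroxy acid 22 (not isolated)
Conditions: LiOH, THF/H2O, 0 °C; cold dilute HCl to pH 4–5, extraction; then PPh3, i-PrO2CN=NCO2i-Pr, THF, 0 °C
Reagents that add atoms: lithium hydroxide [Li+].[OH-]
Why: Saponification to the γ-hydroxy acid and Mitsunobu lactonisation: the C6 alcohol is activated as its alkoxyphosphonium ion and displaced by the carboxylate in a 5-exo SN2 closure with inversion, which turns the cis- into the trans-fused lactone (H6 and H7 trans as in the target).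

Step 15
Reactants: 23 (4E,6R,7S,8R)-8-{[tert-butyl(dimethyl)silyl]oxy}-15-[(4-methoxybenzyl)oxy]-13,14-dinorgermacr-4-en-1(10)-yn-12,6-olide
Product: 25 (4E,6R,7S,8R)-8-{[tert-butyl(dimethyl)silyl]oxy}-11-(diethoxyphosphoryl)-15-[(4-methoxybenzyl)oxy]-13,14-dinorgermacr-4-en-1(10)-yn-12,6-olide (both C11 epimers), via enol phosphate 24 (not isolated)
Conditions: LiN(i-Pr)2 (2.3 equiv), THF, −78 °C; ClP(O)(OEt)2; −78 °C → rt; AcOH
Reagents that add atoms: diethyl chlorophosphate CCOP(=O)(Cl)OCC
Why: O-phosphorylation of the lactone enolate and base-induced 1,3-shift of phosphorus from oxygen to carbon (enol phosphate to β-keto phosphonate rearrangement, known for lactones) install the C11 phosphonate that later becomes the exocyclic methylene; the C11 configuration is irrelevant.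

Step 16
Reactants: 25 (4E,6R,7S,8R)-8-{[tert-butyl(dimethyl)silyl]oxy}-11-(diethoxyphosphoryl)-15-[(4-methoxybenzyl)oxy]-13,14-dinorgermacr-4-en-1(10)-yn-12,6-olide
Product: 26 (4E,6R,7S,8R)-8-{[tert-butyl(dimethyl)silyl]oxy}-11-(diethoxyphosphoryl)-15-hydroxy-13,14-dinorgermacr-4-en-1(10)-yn-12,6-olide
Conditions: 2,3-dichloro-5,6-dicyano-1,4-benzoquinone, CH2Cl2/pH 7 buffer (10:1), 0 °C
Reagents that add atoms: none
Why: Oxidative cleavage of the 4-methoxybenzyl ether (hydride abstraction, then hydrolysis of the oxocarbenium ion); silyl ether, alkyne, phosphonate and lactone are inert.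

Step 17
Reactants: 26 (4E,6R,7S,8R)-8-{[tert-butyl(dimethyl)silyl]oxy}-11-(diethoxyphosphoryl)-15-hydroxy-13,14-dinorgermacr-4-en-1(10)-yn-12,6-olide
Product: 27 (4E,6R,7S,8R)-15-acetoxy-8-{[tert-butyl(dimethyl)silyl]oxy}-11-(diethoxyphosphoryl)-13,14-dinorgermacr-4-en-1(10)-yn-12,6-olide
Conditions: Ac2O, pyridine, CH2Cl2, 0 °C → rt
Reagents that add atoms: acetic anhydride CC(=O)OC(C)=O
Why: O-acetylation of the primary allylic alcohol; pyridine is too weak a base to deprotonate the phosphono lactone.

Step 18
Reactants: 27 (4E,6R,7S,8R)-15-acetoxy-8-{[tert-butyl(dimethyl)silyl]oxy}-11-(diethoxyphosphoryl)-13,14-dinorgermacr-4-en-1(10)-yn-12,6-olide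
Product: 28 (4E,6R,7R,8R)-15-acetoxy-11-(diethoxyphosphoryl)-8-hydroxy-13,14-dinorgermacr-4-en-1(10)-yn-12,6-olide
Conditions: 48% aq. HF, MeCN, 0 °C → rt
Reagents that add atoms: none
Why: Acidic fluoride cleavage of the secondary silyl ether; acetate, lactone and phosphonate are stable to aqueous HF, and the freed 8-hydroxyl is the anchor for the tether.

Step 19
Reactants: 28 (4E,6R,7R,8R)-15-acetoxy-11-(diethoxyphosphoryl)-8-hydroxy-13,14-dinorgermacr-4-en-1(10)-yn-12,6-olide
Product: 30 (1(10)E,4E,6R,7S,8R)-15-acetoxy-11-(diethoxyphosphoryl)-8-O,10-C-(dimethylsilanediyl)-8-hydroxy-13,14-dinorgermacra-1(10),4-dien-12,6-olide (five-membered cyclic siloxane; both ring alkenes ring-cis), via dimethylsilyl ether 29 (not isolated)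
Conditions: (HMe2Si)2NH, 60 °C; evaporate; then Pt2[(CH2=CHSiMe2)2O]3 (cat.), THF, rt
Reagents that add atoms: 1,1,3,3-tetramethyldisilazane C[SiH](C)N[SiH](C)C
Why: O-silylation by the disilazane, then intramolecular hydrosilylation of the homopropargylic alkyne catalysed by zerovalent platinum (5-exo-dig, syn addition) puts silicon on C10 and hydrogen on C1. Syn addition across the cycloalkyne can give only the ring-cis C1=C10 alkene, and the regiochemistry follows from the preference for the five-membered oxasilolane.

Step 20
Reactants: 30 (1(10)E,4E,6R,7S,8R)-15-acetoxy-11-(diethoxyphosphoryl)-8-O,10-C-(dimethylsilanediyl)-8-hydroxy-13,14-dinorgermacra-1(10),4-dien-12,6-olide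
Product: 31 (1(10)E,4E,6R,7R,8R)-15-acetoxy-11-(diethoxyphosphoryl)-8-hydroxy-10-iodo-13,14-dinorgermacra-1(10),4-dien-12,6-olide
Conditions: N-iodosuccinimide, (CF3)2CHOH, 0 °C; aq. NaHCO3
Reagents that add atoms: N-iodosuccinimide O=C1CCC(=O)N1I
Why: Electrophilic ipso-iododesilylation of the alkenylsiloxane (β-silyl cation stabilisation, retention of geometry) gives the vinyl iodide, and the Si–O bond is hydrolysed on work-up to free O8–H; the C4=C5 alkene is deactivated by its two allylic acyloxy groups.

Step 21
Reactants: 31 (1(10)E,4E,6R,7R,8R)-15-acetoxy-11-(diethoxyphosphoryl)-8-hydroxy-10-iodo-13,14-dinorgermacra-1(10),4-dien-12,6-olide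
Product: 32 (1(10)E,4E,6R,7R,8R)-15-acetoxy-11-(diethoxyphosphoryl)-8,14-dihydroxy-13-norgermacra-1(10),4-dien-12,6-olide
Conditions: Bu3SnCH2OH, Pd2(dba)3 (cat.), AsPh3, CuI (cat.), DMF, 50 °C
Reagents that add atoms: (tributylstannyl)methanol CCCC[Sn](CCCC)(CCCC)CO
Why: Stille cross-coupling of the alkenyl iodide with the hydroxymethylstannane attaches C14 to C10 with retention of geometry and at the alcohol oxidation level; the arsine ligand and copper co-catalyst allow a low temperature, so the allylic acetate should not be ionised.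

Step 22
Reactants: 32 (1(10)E,4E,6R,7R,8R)-15-acetoxy-11-(diethoxyphosphoryl)-8,14-dihydroxy-13-norgermacra-1(10),4-dien-12,6-olide
Product: 33 (1(10)E,4E,6R,7R,8R)-15-acetoxy-8,14-dihydroxygermacra-1(10),4,11(13)-trien-12,6-olide
Conditions: 37% aq. CH2O, K2CO3, THF, 0 °C → rt
Reagents that add atoms: formaldehyde C=O
Why: Horner–Wadsworth–Emmons olefination of the phosphono lactone carbanion with formaldehyde under carbonate conditions forms the exocyclic C11=C13 bond; the phosphonate carbon is the only position acidic enough to be deprotonated.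

Step 23
Reactants: 33 (1(10)E,4E,6R,7R,8R)-15-acetoxy-8,14-dihydroxygermacra-1(10),4,11(13)-trien-12,6-olide
Product: 34 (1(10)E,4E,6R,7R,8R)-15-acetoxy-8-hydroxy-14-[(2-methylprop-2-enoyl)oxy]germacra-1(10),4,11(13)-trien-12,6-olide (target; both ring alkenes ring-cis)
Conditions: CH2=C(CH3)COCl (1.05 equiv), 2,4,6-trimethylpyridine, CH2Cl2, −78 °C
Reagents that add atoms: methacryloyl chloride C=C(C)C(=O)Cl
Why: Acylation by an acid chloride with a hindered pyridine base at low temperature is selective for the primary allylic 14-hydroxyl over the hindered secondary 8-hydroxyl and gives the target.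

Compound list

1 | 2-bromoprop-2-en-1-ol | C=C(Br)CO | starting material
2 | 1-{[(2-bromoprop-2-en-1-yl)oxy]methyl}-4-methoxybenzene | C=C(Br)COCc1ccc(OC)cc1 | intermediate
3 | diethyl prop-2-en-1-ylphosphonate | C=CCP(=O)(OCC)OCC | starting material
4 | diethyl [3-(9-borabicyclo[3.3.1]nonan-9-yl)propyl]phosphonate | CCOP(=O)(CCCB1C2CCCC1CCC2)OCC | intermediate (not isolated)
5 | diethyl (4-{[(4-methoxybenzyl)oxy]methyl}pent-4-en-1-yl)phosphonate | CCOP(=O)(CCCC(=C)COCc1ccc(OC)cc1)OCC | intermediate
6 | (3R)-3-{[tert-butyl(dimethyl)silyl]oxy}-5-methoxy-5-oxopentanoic acid | COC(=O)C[C@H](O[Si](C)(C)C(C)(C)C)CC(=O)O | starting material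
7 | methyl (3R)-3-{[tert-butyl(dimethyl)silyl]oxy}-5-hydroxypentanoate | COC(=O)C[C@H](O[Si](C)(C)C(C)(C)C)CCO | intermediate (not isolated)
8 | (4R)-4-{[tert-butyl(dimethyl)silyl]oxy}oxan-2-one | O=C1C[C@H](O[Si](C)(C)C(C)(C)C)CCO1 | intermediate
9 | diethyl [(8R)-8-{[tert-butyl(dimethyl)silyl]oxy}-10-hydroxy-2-{[(4-methoxybenzyl)oxy]methyl}-6-oxodec-1-en-5-yl]phosphonate (C5 epimers) | CCOP(=O)(OCC)C(CCC(=C)COCc1ccc(OC)cc1)C(=O)C[C@H](O[Si](C)(C)C(C)(C)C)CCO | intermediate
10 | diethyl [(8R)-8-{[tert-butyl(dimethyl)silyl]oxy}-2-{[(4-methoxybenzyl)oxy]methyl}-6,10-dioxodec-1-en-5-yl]phosphonate | CCOP(=O)(OCC)C(CCC(=C)COCc1ccc(OC)cc1)C(=O)C[C@H](O[Si](C)(C)C(C)(C)C)CC=O | intermediate (not isolated)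
11 | (5R)-5-{[tert-butyl(dimethyl)silyl]oxy}-2-(3-{[(4-methoxybenzyl)oxy]methyl}but-3-en-1-yl)cyclohex-2-en-1-one | O=C1C[C@H](O[Si](C)(C)C(C)(C)C)CC=C1CCC(=C)COCc1ccc(OC)cc1 | intermediate
12 | (5R)-5-{[tert-butyl(dimethyl)silyl]oxy}-1-ethenyl-2-(3-{[(4-methoxybenzyl)oxy]methyl}but-3-en-1-yl)cyclohex-2-en-1-ol (C1 epimers) | C=CC1(O)C[C@H](O[Si](C)(C)C(C)(C)C)CC=C1CCC(=C)COCc1ccc(OC)cc1 | intermediate
13 | (3R)-3-{[tert-butyl(dimethyl)silyl]oxy}-6-{[(4-methoxybenzyl)oxy]methyl}-3,4,7,8-tetrahydronaphthalen-4a(2H)-ol (C4a epimers) | OC12C[C@H](O[Si](C)(C)C(C)(C)C)CC=C1CCC(COCc3ccc(OC)cc3)=C2 | intermediate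
14 | (3S)-3-{[tert-butyl(dimethyl)silyl]oxy}-6-{[(4-methoxybenzyl)oxy]methyl}-3,4,7,8-tetrahydronaphthalen-1(2H)-one | O=C1C[C@@H](O[Si](C)(C)C(C)(C)C)CC2=C1CCC(COCc3ccc(OC)cc3)=C2 | intermediate
15 | (3S,4aR,8aS)-3-{[tert-butyl(dimethyl)silyl]oxy}-4a,8a-epoxy-6-{[(4-methoxybenzyl)oxy]methyl}-3,4,4a,7,8,8a-hexahydronaphthalen-1(2H)-one | O=C1C[C@@H](O[Si](C)(C)C(C)(C)C)C[C@]23O[C@]12CCC(COCc4ccc(OC)cc4)=C3 | intermediate (key-step precursor)
16 | 4-methylbenzenesulfonylhydrazone of 15 at the ketone carbon (germacrane C10) | Cc1ccc(cc1)S(=O)(=O)NN=C1C[C@@H](O[Si](C)(C)C(C)(C)C)C[C@]23O[C@]12CCC(COCc4ccc(OC)cc4)=C3 | intermediate (not isolated)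
17 | (2E,9R)-9-{[tert-butyl(dimethyl)silyl]oxy}-3-{[(4-methoxybenzyl)oxy]methyl}cyclodec-2-en-6-yn-1-one | C1C#CCC/C(COCc2ccc(OC)cc2)=C\C(=O)C[C@@H]1O[Si](C)(C)C(C)(C)C | intermediate (key-step product)
18 | methyl [(1S,3E,10R)-10-{[tert-butyl(dimethyl)silyl]oxy}-4-{[(4-methoxybenzyl)oxy]methyl}-2-oxocyclodec-3-en-7-yn-1-yl]acetate | C1C#CCC/C(COCc2ccc(OC)cc2)=C\C(=O)[C@@H](CC(=O)OC)[C@@H]1O[Si](C)(C)C(C)(C)C | intermediate
19 | methyl [(1R,3E,10R)-10-{[tert-butyl(dimethyl)silyl]oxy}-4-{[(4-methoxybenzyl)oxy]methyl}-2-oxocyclodec-3-en-7-yn-1-yl]acetate | C1C#CCC/C(COCc2ccc(OC)cc2)=C\C(=O)[C@H](CC(=O)OC)[C@@H]1O[Si](C)(C)C(C)(C)C | intermediate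
20 | methyl [(1S,2S,3E,10R)-10-{[tert-butyl(dimethyl)silyl]oxy}-2-hydroxy-4-{[(4-methoxybenzyl)oxy]methyl}cyclodec-3-en-7-yn-1-yl]acetate | C1C#CCC/C(COCc2ccc(OC)cc2)=C\[C@H](O)[C@H](CC(=O)OC)[C@@H]1O[Si](C)(C)C(C)(C)C | intermediate (not isolated)
21 | (4E,6S,7S,8R)-8-{[tert-butyl(dimethyl)silyl]oxy}-15-[(4-methoxybenzyl)oxy]-13,14-dinorgermacr-4-en-1(10)-yn-12,6-olide (cis-fused) | C1C#CCC/C(COCc3ccc(OC)cc3)=C\[C@@H]2OC(=O)C[C@@H]2[C@@H]1O[Si](C)(C)C(C)(C)C | intermediate
22 | [(1S,2S,3E,10R)-10-{[tert-butyl(dimethyl)silyl]oxy}-2-hydroxy-4-{[(4-methoxybenzyl)oxy]methyl}cyclodec-3-en-7-yn-1-yl]acetic acid | C1C#CCC/C(COCc2ccc(OC)cc2)=C\[C@H](O)[C@H](CC(=O)O)[C@@H]1O[Si](C)(C)C(C)(C)C | intermediate (not isolated)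
23 | (4E,6R,7S,8R)-8-{[tert-butyl(dimethyl)silyl]oxy}-15-[(4-methoxybenzyl)oxy]-13,14-dinorgermacr-4-en-1(10)-yn-12,6-olide (trans-fused) | C1C#CCC/C(COCc3ccc(OC)cc3)=C\[C@H]2OC(=O)C[C@@H]2[C@@H]1O[Si](C)(C)C(C)(C)C | intermediate
24 | diethyl enol phosphate of 23 (C11=C12, phosphate on the former carbonyl oxygen) | C1C#CCC/C(COCc3ccc(OC)cc3)=C\[C@H]2OC(OP(=O)(OCC)OCC)=C[C@@H]2[C@@H]1O[Si](C)(C)C(C)(C)C | intermediate (not isolated)
25 | (4E,6R,7S,8R)-8-{[tert-butyl(dimethyl)silyl]oxy}-11-(diethoxyphosphoryl)-15-[(4-methoxybenzyl)oxy]-13,14-dinorgermacr-4-en-1(10)-yn-12,6-olide (C11 epimers) | C1C#CCC/C(COCc3ccc(OC)cc3)=C\[C@H]2OC(=O)C(P(=O)(OCC)OCC)[C@@H]2[C@@H]1O[Si](C)(C)C(C)(C)C | intermediate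
26 | (4E,6R,7S,8R)-8-{[tert-butyl(dimethyl)silyl]oxy}-11-(diethoxyphosphoryl)-15-hydroxy-13,14-dinorgermacr-4-en-1(10)-yn-12,6-olide | C1C#CCC/C(CO)=C\[C@H]2OC(=O)C(P(=O)(OCC)OCC)[C@@H]2[C@@H]1O[Si](C)(C)C(C)(C)C | intermediate
27 | (4E,6R,7S,8R)-15-acetoxy-8-{[tert-butyl(dimethyl)silyl]oxy}-11-(diethoxyphosphoryl)-13,14-dinorgermacr-4-en-1(10)-yn-12,6-olide | C1C#CCC/C(COC(C)=O)=C\[C@H]2OC(=O)C(P(=O)(OCC)OCC)[C@@H]2[C@@H]1O[Si](C)(C)C(C)(C)C | intermediate
28 | (4E,6R,7R,8R)-15-acetoxy-11-(diethoxyphosphoryl)-8-hydroxy-13,14-dinorgermacr-4-en-1(10)-yn-12,6-olide | C1C#CCC/C(COC(C)=O)=C\[C@H]2OC(=O)C(P(=O)(OCC)OCC)[C@@H]2[C@@H]1O | intermediate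
29 | 8-O-(dimethylsilyl) ether of 28 | C1C#CCC/C(COC(C)=O)=C\[C@H]2OC(=O)C(P(=O)(OCC)OCC)[C@@H]2[C@@H]1O[SiH](C)C | intermediate (not isolated)
30 | (1(10)E,4E,6R,7S,8R)-15-acetoxy-11-(diethoxyphosphoryl)-8-O,10-C-(dimethylsilanediyl)-8-hydroxy-13,14-dinorgermacra-1(10),4-dien-12,6-olide | C[Si]1(C)O[C@H]2[C@H]3C(P(=O)(OCC)OCC)C(=O)O[C@@H]3/C=C(COC(C)=O)\CC/C=C1\C2 | intermediate
31 | (1(10)E,4E,6R,7R,8R)-15-acetoxy-11-(diethoxyphosphoryl)-8-hydroxy-10-iodo-13,14-dinorgermacra-1(10),4-dien-12,6-olide | C1/C(I)=C\CC/C(COC(C)=O)=C\[C@H]2OC(=O)C(P(=O)(OCC)OCC)[C@@H]2[C@@H]1O | intermediate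
32 | (1(10)E,4E,6R,7R,8R)-15-acetoxy-11-(diethoxyphosphoryl)-8,14-dihydroxy-13-norgermacra-1(10),4-dien-12,6-olide | C1/C(CO)=C\CC/C(COC(C)=O)=C\[C@H]2OC(=O)C(P(=O)(OCC)OCC)[C@@H]2[C@@H]1O | intermediate
33 | (1(10)E,4E,6R,7R,8R)-15-acetoxy-8,14-dihydroxygermacra-1(10),4,11(13)-trien-12,6-olide | C1/C(CO)=C\CC/C(COC(C)=O)=C\[C@H]2OC(=O)C(=C)[C@@H]2[C@@H]1O | intermediate
34 | (1(10)E,4E,6R,7R,8R)-15-acetoxy-8-hydroxy-14-[(2-methylprop-2-enoyl)oxy]germacra-1(10),4,11(13)-trien-12,6-olide | C=C(C)C(=O)OC/C1=C/CC/C(COC(C)=O)=C\[C@H]2OC(=O)C(=C)[C@@H]2[C@H](O)C1 | target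

Total step count: 23 steps. Longest linear sequence: 22 steps (1 → 2 → 5 → 9 → 11 → 12 → 13 → 14 → 15 → 17 → 18 → 19 → 21 → 23 → 25 → 26 → 27 → 28 → 30 → 31 → 32 → 33 → 34); the branch from 6 joins at step 4.

Steps least certain to work

Step 10 (key step). What may go wrong: diversion before fragmentation, by acid-promoted opening of the vinyl oxirane by acetate or by the hydrazide nitrogen, by loss of the β-silyloxy group, or by condensation of the product enone with a second hydrazide. Fallback with a neutral, thermal trigger: 15 is condensed with 1-amino-2-phenylaziridine (CH2Cl2, 0 °C) to the N-aziridinyl imine F1, which is heated in toluene (80–110 °C). Loss of styrene gives the diazo compound, which opens the oxirane and fragments with loss of N2. The fallback sets out from 15 and comes back at 17.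

Step 9. What may go wrong: base-induced β-elimination of the C8 silyloxy group followed by aromatisation of ring A, or slow and 1,6-directed attack on the hindered tetrasubstituted alkene. Fallback by hydroxyl-directed epoxidation: Luche reduction of 14 (NaBH4, CeCl3·7H2O, MeOH) should give the cis-1,3 allylic alcohol F2. VO(acac)2 with t-BuOOH epoxidises the C1=C6 bond syn to the C10 hydroxyl to the epoxy alcohol F3, and Dess–Martin oxidation gives the epoxy ketone F4, the C1/C6 epimer of 15. Under the conditions of step 10 its tosylhydrazone F5 fragments to the same product. The fallback sets out from 14 and comes back at 17.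

Step 12 (with step 11). What may go wrong: poor facial selectivity in the kinetic protonation, re-equilibration to the 7,8-trans ketone, or β-elimination from the enolate. Fallback by chelation in place of steric control: 17 is desilylated (48% aq. HF, MeCN) to the β-hydroxy enynone F6. Its alkoxide–enolate dianion (LiN(i-Pr)2, 2.2 equiv, THF, −78 °C) is alkylated with methyl bromoacetate; the lithium chelate between O6 and O8 should direct the electrophile to the face that places the new substituent cis to O8 (Fráter–Seebach-type alkylation). The alkoxide is silylated in the same flask (t-BuMe2SiOSO2CF3, 2,6-lutidine, −78 °C). The fallback sets out from 17 and comes back at 19.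

Step 14 (with step 13). What may go wrong: closure with retention through an acyloxyphosphonium pathway, ionisation of the allylic C6–O bond with scrambling, or elimination. Fallback by intermolecular inversion: 21 is opened with MeNH(OMe)·HCl and AlMe3 to the hydroxy Weinreb amide F7. Mitsunobu esterification with 4-nitrobenzoic acid inverts C6 and gives the ester F8. K2CO3 in MeOH frees the inverted hydroxy amide F9, which closes to the trans-fused lactone on treatment with pyridinium 4-toluenesulfonate. The fallback sets out from 21 and comes back at 23.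

Step 21. What may go wrong: ionisation of the C15 allylic acetate or of the allylic lactone C6–O bond by zerovalent palladium, slow transfer of the hydroxymethyl group with competing butyl transfer, or protodeiodination. Fallback without zerovalent palladium: Nozaki–Hiyama–Kishi reaction of 31 with paraformaldehyde (CrCl2, NiCl2 cat., DMF/THF, rt). It makes no new compound, sets out from 31 and comes back at 32.

Further compounds

F1 | step 10 | N-aziridinyl imine of 15 at C10 (hydrazone with 1-amino-2-phenylaziridine) | c1ccccc1C1CN1N=C1C[C@@H](O[Si](C)(C)C(C)(C)C)C[C@]23O[C@]12CCC(COCc4ccc(OC)cc4)=C3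
F2 | step 9 | (1S,3S)-3-{[tert-butyl(dimethyl)silyl]oxy}-6-{[(4-methoxybenzyl)oxy]methyl}-1,2,3,4,7,8-hexahydronaphthalen-1-ol | O[C@H]1C[C@@H](O[Si](C)(C)C(C)(C)C)CC2=C1CCC(COCc3ccc(OC)cc3)=C2
F3 | step 9 | 4a,8a-epoxide of F2 with the oxirane oxygen cis to the C1 hydroxyl and to the silyloxy group | O[C@H]1C[C@@H](O[Si](C)(C)C(C)(C)C)C[C@@]23O[C@@]12CCC(COCc4ccc(OC)cc4)=C3
F4 | step 9 | (3S,4aS,8aR)-3-{[tert-butyl(dimethyl)silyl]oxy}-4a,8a-epoxy-6-{[(4-methoxybenzyl)oxy]methyl}-3,4,4a,7,8,8a-hexahydronaphthalen-1(2H)-one | O=C1C[C@@H](O[Si](C)(C)C(C)(C)C)C[C@@]23O[C@@]12CCC(COCc4ccc(OC)cc4)=C3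
F5 | step 9 | 4-methylbenzenesulfonylhydrazone of F4 | Cc1ccc(cc1)S(=O)(=O)NN=C1C[C@@H](O[Si](C)(C)C(C)(C)C)C[C@@]23O[C@@]12CCC(COCc4ccc(OC)cc4)=C3
F6 | step 12 | (2E,9R)-9-hydroxy-3-{[(4-methoxybenzyl)oxy]methyl}cyclodec-2-en-6-yn-1-one | C1C#CCC/C(COCc2ccc(OC)cc2)=C\C(=O)C[C@@H]1O
F7 | step 14 | 2-[(1S,2S,3E,10R)-10-{[tert-butyl(dimethyl)silyl]oxy}-2-hydroxy-4-{[(4-methoxybenzyl)oxy]methyl}cyclodec-3-en-7-yn-1-yl]-N-methoxy-N-methylacetamide | C1C#CCC/C(COCc2ccc(OC)cc2)=C\[C@H](O)[C@H](CC(=O)N(C)OC)[C@@H]1O[Si](C)(C)C(C)(C)C
F8 | step 14 | 4-nitrobenzoate of the C6-inverted alcohol derived from F7 | C1C#CCC/C(COCc2ccc(OC)cc2)=C\[C@@H](OC(=O)c2ccc(cc2)[N+](=O)[O-])[C@H](CC(=O)N(C)OC)[C@@H]1O[Si](C)(C)C(C)(C)C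
F9 | step 14 | 2-[(1S,2R,3E,10R)-10-{[tert-butyl(dimethyl)silyl]oxy}-2-hydroxy-4-{[(4-methoxybenzyl)oxy]methyl}cyclodec-3-en-7-yn-1-yl]-N-methoxy-N-methylacetamide | C1C#CCC/C(COCc2ccc(OC)cc2)=C\[C@@H](O)[C@H](CC(=O)N(C)OC)[C@@H]1O[Si](C)(C)C(C)(C)C
F0 | step 21 | none | none
A1 | alternative 1 | O8-tert-butyldimethylsilyl ether of the target | C=C(C)C(=O)OC/C1=C/CC/C(COC(C)=O)=C\[C@H]2OC(=O)C(=C)[C@@H]2[C@H](O[Si](C)(C)C(C)(C)C)C1
A2 | alternative 1 | ten-membered diene acid (C4=C15 and ring-cis C5=C6; 2-substituted acrylic acid on C7; O8 silyl ether; O14 methacrylate) | C=C(C)C(=O)OC/C1=C/CCC(=C)/C=C\[C@H](C(=C)C(=O)O)[C@H](O[Si](C)(C)C(C)(C)C)C1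
A3 | alternative 2 | ten-membered carbocycle with C2 phenylsulfonyl group and fused 3-methylenetetrahydrofuran; O8 and O14 TBS ethers; O15 TIPS ether | CC(C)(C)[Si](C)(C)OC/C1=C/[C@@H](S(=O)(=O)c2ccccc2)C/C(CO[Si](C(C)C)(C(C)C)C(C)C)=C\[C@H]3OCC(=C)[C@@H]3[C@H](O[Si](C)(C)C(C)(C)C)C1
A4 | alternative 2 | open-chain C2 allylic phenyl sulfone with C3 primary allylic bromide | O=S(=O)(c1ccccc1)C/C=C(/CO[Si](C)(C)C(C)(C)C)C[C@@H](O[Si](C)(C)C(C)(C)C)[C@H]1C(=C)CO[C@@H]1/C=C(/CO[Si](C(C)C)(C(C)C)C(C)C)CBr
A5 | alternative 3 | ten-membered carbocycle with fused 3-methylenetetrahydrofuran and free C8 hydroxyl; O14 TBS ether; O15 TIPS ether | CC(C)(C)[Si](C)(C)OC/C1=C/CC/C(CO[Si](C(C)C)(C(C)C)C(C)C)=C\[C@H]2OCC(=C)[C@@H]2[C@H](O)C1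
A6 | alternative 3 | thirteen-membered cyclic ether with C8 tributylstannyl group and fused 2,5-dihydrofuran | CCCC[Sn](CCCC)(CCCC)[C@@H]1C/C(CO[Si](C)(C)C(C)(C)C)=C\CC/C(CO[Si](C(C)C)(C(C)C)C(C)C)=C\[C@H]2OCC(CO1)=C2
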